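**Retrosynthetic overview**
- The target is read as (3R,4R), with the epoxide oxygen trans to the tertiary methoxy group. It comes from its bis-benzyl ether, and the spiro-epoxide is closed last (O–CH2 bond) from a tertiary/primary 1,2-diol, which comes from an α-hydroxy methyl ester.
- The α-hydroxy ester comes from a one-pot biomimetic ring contraction: enantioselective oxidative methoxylation of an atromentin-type hydroxy-methoxy terphenylquinone to a cyclohexene-1,2,4-trione, then benzilic ester rearrangement. This forms the cyclopentenone and both stereocentres.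
- The terphenylquinone comes from a double Suzuki coupling of 2,5-dibromo-3,6-dimethoxybenzoquinone (from bromanil) with 4-(benzyloxy)phenylboronic acid, then mono-hydrolysis.
- Ring order: the quinone ring is bought, contracted to the cyclopentenone, and the spiro-epoxide is formed last.

Assumption: both antipodes of the chiral iodoarene catalyst are equally accessible from (S)- or (R)-lactate; the one that gives the drawn configuration is used, and the sense of induction is checked in the first run.

**Step 1**
Reactants: 1 tetrabromo-1,4-benzoquinone (bromanil)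
Product: 2 2,5-dibromo-3,6-dimethoxy-1,4-benzoquinone
Conditions: NaOMe (2.05 equiv), MeOH, 0 °C to rt
Reagents that add atoms: sodium methoxide, [Na+].[O-]C
Why: Addition–elimination (vinylogous acyl substitution) of methoxide on the haloquinone; the first methoxy group deactivates its own enone unit, so the second methoxide enters the other enone unit para to the first, giving the 2,5-dibromo-3,6-dimethoxy pattern, and no stereocentre is formed.

**Step 2**
Reactants: 2 2,5-dibromo-3,6-dimethoxy-1,4-benzoquinone; 3 4-(benzyloxy)phenylboronic acid (2.4 equiv)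
Product: 5 2,5-bis[4-(benzyloxy)phenyl]-3-hydroxy-6-methoxy-1,4-benzoquinone, via dimethoxyquinone 4 (not isolated)
Conditions: Pd(dppf)Cl2 (5 mol%), K3PO4, dioxane, 90 °C; then 1 M aq LiOH, 40 °C; HCl
Reagents that add atoms: lithium hydroxide, [Li+].[OH-] (supplies the oxygen of the new hydroxyl)
Why: Twofold Suzuki–Miyaura coupling at the two vinylogous acyl bromide carbons builds the terphenylquinone, and aqueous hydroxide then cleaves one vinylogous methyl ester by addition–elimination, the reaction pausing at the mono-acid because its delocalised anion is far less electrophilic; no stereocentre is formed.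

**Step 3**
Reactants: 5 2,5-bis[4-(benzyloxy)phenyl]-3-hydroxy-6-methoxy-1,4-benzoquinone
Product: 7 methyl (1S,5R)-2,5-bis[4-(benzyloxy)phenyl]-1-hydroxy-3,5-dimethoxy-4-oxocyclopent-2-ene-1-carboxylate, via trione 6 (not isolated)
Conditions: enantiopure C2-symmetric 2,2'-[(2-iodo-1,3-phenylene)bis(oxy)]bis(N-mesitylpropanamide) (10 mol%, enantiomer chosen to deliver (3S)-6), mCPBA (1.2 equiv), MeOH (10 equiv), CH2Cl2, −20 °C; Me2S; then Et3N (3 equiv), MeOH, −20 to 0 °C
Reagents that add atoms: methanol, CO (two molecules: one becomes the tertiary methyl ether, one the ester methoxy group)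
Why: Proposed new method: mCPBA turns the chiral aryl iodide into a trivalent iodine species that binds the acidic enol oxygen of 5 and lets methanol attack C3 from one face only (closest known reactions: chiral-aryl-iodide-catalysed enantioselective oxidative dearomatisation of phenols and naphthols to ortho-quinol derivatives, and PhI(OAc)2 α-oxygenation of 1,3-dicarbonyl enols), which sets the methoxy-bearing centre (3S in 6); the non-enolisable 1,2-dione then undergoes the biomimetic benzilic ester rearrangement (the ring contraction of the Hooker oxidation), in which methanol adds to C2 and C3 migrates to C1 with retention, the new carbinol centre (1S) forming with its CO2Me group trans to the bulky aryl group and its oxygen anti to the C–OMe dipole.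

**Step 4**
Reactants: 7 methyl (1S,5R)-2,5-bis[4-(benzyloxy)phenyl]-1-hydroxy-3,5-dimethoxy-4-oxocyclopent-2-ene-1-carboxylate
Product: 8 (4R,5R)-3,5-bis[4-(benzyloxy)phenyl]-4-hydroxy-4-(hydroxymethyl)-2,5-dimethoxycyclopent-2-en-1-one
Conditions: BH3·SMe2 (1.2 equiv), NaBH4 (5 mol%), THF, 0 °C to rt; MeOH
Reagents that add atoms: none
Why: Hydroxyl-directed borane reduction of an α-hydroxy ester (Saito conditions): the alkoxyborane formed at the tertiary OH reaches only the ester on the same carbon through a five-membered chelate, while the hindered conjugated ring ketone lies outside this tether and reacts more slowly with free borane; both stereocentres are untouched.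

**Step 5**
Reactants: 8 (4R,5R)-3,5-bis[4-(benzyloxy)phenyl]-4-hydroxy-4-(hydroxymethyl)-2,5-dimethoxycyclopent-2-en-1-one
Product: 10 (3R,4R)-4,7-bis[4-(benzyloxy)phenyl]-4,6-dimethoxy-1-oxaspiro[2.4]hept-6-en-5-one, via primary mesylate 9 (not isolated)
Conditions: MsCl (1.05 equiv), Et3N, CH2Cl2, −20 °C; then DBU, 0 °C to rt
Reagents that add atoms: methanesulfonyl chloride, CS(=O)(=O)Cl (its atoms are in 9 only and are absent from 10)
Why: Selective sulfonylation of the primary hydroxyl and intramolecular Williamson closure (3-exo-tet) by the tertiary alkoxide form only the O–CH2 bond, so the spiro carbon keeps its configuration and the epoxide oxygen ends trans to the neighbouring methoxy group.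

**Step 6**
Reactants: 10 (3R,4R)-4,7-bis[4-(benzyloxy)phenyl]-4,6-dimethoxy-1-oxaspiro[2.4]hept-6-en-5-one
Product: 11 (3R,4R)-4,7-bis(4-hydroxyphenyl)-4,6-dimethoxy-1-oxaspiro[2.4]hept-6-en-5-one (CNP0504072.1)
Conditions: H2 (1 atm), 10% Pd/C, EtOAc, rt
Reagents that add atoms: none
Why: Catalytic hydrogenolysis cleaves the two phenolic benzyl ethers much faster than it touches the hindered non-benzylic spiro-epoxide, the quaternary benzylic methyl ether or the tetrasubstituted enone, so both stereocentres are carried through unchanged.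

**Compound list**
1 | tetrabromo-1,4-benzoquinone (bromanil) | O=C1C(Br)=C(Br)C(=O)C(Br)=C1Br | starting material
2 | 2,5-dibromo-3,6-dimethoxy-1,4-benzoquinone | COC1=C(Br)C(=O)C(OC)=C(Br)C1=O | intermediate
3 | 4-(benzyloxy)phenylboronic acid | OB(O)c1ccc(OCc2ccccc2)cc1 | starting material
4 | 2,5-bis[4-(benzyloxy)phenyl]-3,6-dimethoxy-1,4-benzoquinone | COC1=C(c2ccc(OCc3ccccc3)cc2)C(=O)C(OC)=C(c2ccc(OCc3ccccc3)cc2)C1=O | intermediate (not isolated)
5 | 2,5-bis[4-(benzyloxy)phenyl]-3-hydroxy-6-methoxy-1,4-benzoquinone | COC1=C(c2ccc(OCc3ccccc3)cc2)C(=O)C(O)=C(c2ccc(OCc3ccccc3)cc2)C1=O | intermediate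
6 | (3S)-3,6-bis[4-(benzyloxy)phenyl]-3,5-dimethoxycyclohex-5-ene-1,2,4-trione | COC1=C(c2ccc(OCc3ccccc3)cc2)C(=O)C(=O)[C@](OC)(c2ccc(OCc3ccccc3)cc2)C1=O | intermediate (not isolated)
7 | methyl (1S,5R)-2,5-bis[4-(benzyloxy)phenyl]-1-hydroxy-3,5-dimethoxy-4-oxocyclopent-2-ene-1-carboxylate | COC1=C(c2ccc(OCc3ccccc3)cc2)[C@@](O)(C(=O)OC)[C@](OC)(c2ccc(OCc3ccccc3)cc2)C1=O | intermediate
8 | (4R,5R)-3,5-bis[4-(benzyloxy)phenyl]-4-hydroxy-4-(hydroxymethyl)-2,5-dimethoxycyclopent-2-en-1-one | COC1=C(c2ccc(OCc3ccccc3)cc2)[C@@](O)(CO)[C@](OC)(c2ccc(OCc3ccccc3)cc2)C1=O | intermediate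
9 | [(1R,5R)-2,5-bis[4-(benzyloxy)phenyl]-1-hydroxy-3,5-dimethoxy-4-oxocyclopent-2-en-1-yl]methyl methanesulfonate | COC1=C(c2ccc(OCc3ccccc3)cc2)[C@@](O)(COS(C)(=O)=O)[C@](OC)(c2ccc(OCc3ccccc3)cc2)C1=O | intermediate (not isolated)
10 | (3R,4R)-4,7-bis[4-(benzyloxy)phenyl]-4,6-dimethoxy-1-oxaspiro[2.4]hept-6-en-5-one | COC1=C(c2ccc(OCc3ccccc3)cc2)[C@@]2(CO2)[C@](OC)(c2ccc(OCc3ccccc3)cc2)C1=O | intermediate
11 | (3R,4R)-4,7-bis(4-hydroxyphenyl)-4,6-dimethoxy-1-oxaspiro[2.4]hept-6-en-5-one | COC1=C(c2ccc(O)cc2)[C@@]2(CO2)[C@](OC)(c2ccc(O)cc2)C1=O | target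

**Total step count:** 6. **Longest linear sequence:** 6 (from bromanil 1; boronic acid 3 is bought).

**Three steps most likely to fail**

Step 3 is the largest risk: neither the enantioselectivity of the iodoarene-catalysed methoxylation nor the diastereoselectivity of the ring contraction has direct precedent, and a stronger base could open the β-hydroxy ketone by retro-aldol. The fallback sets out from 5 and gives up catalytic induction for a resolution that costs no extra step. Oxidise 5 with achiral PhI(OAc)2 (1.1 equiv) and MeOH (5 equiv) in CH2Cl2 at 0 °C; this gives the trione as a racemate, that is 6 together with its enantiomer (3R)-3,6-bis[4-(benzyloxy)phenyl]-3,5-dimethoxycyclohex-5-ene-1,2,4-trione F1. Strip the volatiles and trigger the ring contraction in THF at −40 °C with potassium (1R,2S,5R)-menthoxide in place of methanol, so that the nucleophile that becomes the carboxyl group is also the resolving group. The two esters, (1R,2S,5R)-menthyl (1S,5R)-2,5-bis[4-(benzyloxy)phenyl]-1-hydroxy-3,5-dimethoxy-4-oxocyclopent-2-ene-1-carboxylate F2 and (1R,2S,5R)-menthyl (1R,5S)-2,5-bis[4-(benzyloxy)phenyl]-1-hydroxy-3,5-dimethoxy-4-oxocyclopent-2-ene-1-carboxylate F3, are diastereomers and are separated on silica or by crystallisation (at most 50% of F2). F2 is reduced with BH3·SMe2 and catalytic NaBH4 as in step 4, which expels menthol and comes back to the route at 8.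

Step 4 may over-reduce: borane can also attack the ring ketone. The fallback sets out from 7 and stops asking for chemoselectivity in the reduction. LiAlH4 (THF, −20 to 0 °C) reduces ester and ketone together to (4R,5S)-3,5-bis[4-(benzyloxy)phenyl]-4-(hydroxymethyl)-2,5-dimethoxycyclopent-2-ene-1,4-diol F4 (both C1 epimers). Activated MnO2 (CH2Cl2, rt) then re-oxidises only the allylic secondary alcohol, which removes the extra stereocentre and comes back to the route at 8.

Step 6 may damage the allylic spiro-epoxide or the benzylic methyl ether under hydrogenolysis. The fallback sets out from 8 and reverses the order of the endgame so that no epoxide ever meets hydrogen. The benzyl ethers of 8 are hydrogenolysed first (H2, 10% Pd/C, EtOAc/MeOH) to (4R,5R)-4-hydroxy-4-(hydroxymethyl)-3,5-bis(4-hydroxyphenyl)-2,5-dimethoxycyclopent-2-en-1-one F5. The epoxide is then closed last by Mitsunobu cyclodehydration (PPh3, DIAD, THF, 0 °C to rt): the primary oxyphosphonium sits on a neopentyl-type carbon, which blocks intermolecular attack by the free phenols while the adjacent tertiary oxygen closes the three-membered ring with retention at the spiro carbon. This comes back to the route at 11.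

**Further compounds**
F1 | step 3 | (3R)-3,6-bis[4-(benzyloxy)phenyl]-3,5-dimethoxycyclohex-5-ene-1,2,4-trione (enantiomer of 6, formed with 6 as the racemate) | COC1=C(c2ccc(OCc3ccccc3)cc2)C(=O)C(=O)[C@@](OC)(c2ccc(OCc3ccccc3)cc2)C1=O
F2 | step 3 | (1R,2S,5R)-menthyl (1S,5R)-2,5-bis[4-(benzyloxy)phenyl]-1-hydroxy-3,5-dimethoxy-4-oxocyclopent-2-ene-1-carboxylate | COC1=C(c2ccc(OCc3ccccc3)cc2)[C@@](O)(C(=O)O[C@@H]2C[C@H](C)CC[C@H]2C(C)C)[C@](OC)(c2ccc(OCc3ccccc3)cc2)C1=O
F3 | step 3 | (1R,2S,5R)-menthyl (1R,5S)-2,5-bis[4-(benzyloxy)phenyl]-1-hydroxy-3,5-dimethoxy-4-oxocyclopent-2-ene-1-carboxylate | COC1=C(c2ccc(OCc3ccccc3)cc2)[C@](O)(C(=O)O[C@@H]2C[C@H](C)CC[C@H]2C(C)C)[C@@](OC)(c2ccc(OCc3ccccc3)cc2)C1=O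
F4 | step 4 | (4R,5S)-3,5-bis[4-(benzyloxy)phenyl]-4-(hydroxymethyl)-2,5-dimethoxycyclopent-2-ene-1,4-diol (both C1 epimers) | COC1=C(c2ccc(OCc3ccccc3)cc2)[C@@](O)(CO)[C@](OC)(c2ccc(OCc3ccccc3)cc2)C1O
F5 | step 6 | (4R,5R)-4-hydroxy-4-(hydroxymethyl)-3,5-bis(4-hydroxyphenyl)-2,5-dimethoxycyclopent-2-en-1-one | COC1=C(c2ccc(O)cc2)[C@@](O)(CO)[C@](OC)(c2ccc(O)cc2)C1=O
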